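**Plan**
- The chain is numbered C1 (benzylic, on guaiacyl ring A) to C7 (benzylic, on syringyl ring B). The C3 carbonyl sits between sp3 C2 and sp2 C4 of the E C4=C5 alkene, which is the place where carbon monoxide can be inserted between an alkylborane and an alkenyl iodide.
- Retrosynthesis: the two phenolic O–Si bonds are cut first. Then C2–C3 and C3–C4 are cut together, giving a primary B-alkyl-9-BBN (ring A, C1–C2), carbon monoxide (C3) and an (E)-alkenyl iodide (ring B, C4–C7).
- Forward: the iodide arm is built from 4-allyl-2,6-dimethoxyphenol and the borane from 2-methoxy-4-vinylphenol. One palladium-catalysed carbonylative coupling then joins the whole chain; no ring is formed anywhere.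
- Stereochemistry: there are no stereocentres. The E C4=C5 geometry is set in the iodoolefination and carried unchanged through the coupling.
- A final fluoride desilylation frees both phenols.

Key step: step 7

Remark on the chemistry: the ring A B-alkyl-9-BBN cannot be chromatographed; it is assumed to be prepared as a THF solution under argon and used as that solution in the coupling.

**Step 1**
Reactants: 1 4-allyl-2,6-dimethoxyphenol
Product: 2 (4-allyl-2,6-dimethoxyphenoxy)(tert-butyl)dimethylsilane
Conditions: TBSCl, imidazole, DMAP (cat.), DMF, rt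
Reagents that add atoms: tert-butyldimethylsilyl chloride (TBSCl), CC(C)(C)[Si](C)(C)Cl
Why: Imidazole-mediated silylation of a phenol is reliable even for a hydroxyl flanked by two methoxy groups, and the silyl ether removes the acidic O–H that would consume 9-BBN and the chromium reagents later.

**Step 2**
Reactants: 2 (4-allyl-2,6-dimethoxyphenoxy)(tert-butyl)dimethylsilane; 3 9-borabicyclo[3.3.1]nonane (9-BBN)
Product: 5 3-[4-(tert-butyldimethylsilyloxy)-3,5-dimethoxyphenyl]propan-1-ol, via B-alkyl-9-BBN adduct 4 (not isolated)
Conditions: 9-BBN, THF, 0 °C to rt; then NaBO3·4H2O, H2O, rt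
Reagents that add atoms: sodium perborate tetrahydrate NaBO3·4H2O (dimeric peroxoborate, supplies the hydroxyl oxygen), [Na+].[Na+].O[B-]1(O)OO[B-](O)(O)OO1.O.O.O.O.O.O
Why: Hydroboration–oxidation: 9-BBN adds to the terminal allyl alkene with boron on the end carbon, and the mild perborate oxidation of the C–B bond should give the primary alcohol without stripping the aryl silyl ether.

**Step 3**
Reactants: 5 3-[4-(tert-butyldimethylsilyloxy)-3,5-dimethoxyphenyl]propan-1-ol
Product: 6 3-[4-(tert-butyldimethylsilyloxy)-3,5-dimethoxyphenyl]propanal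
Conditions: Dess–Martin periodinane, CH2Cl2, rt
Reagents that add atoms: none
Why: Dess–Martin oxidation stops cleanly at the aldehyde under non-aqueous, nearly neutral conditions that leave the silyl ether and the electron-rich arene alone.

**Step 4**
Reactants: 6 3-[4-(tert-butyldimethylsilyloxy)-3,5-dimethoxyphenyl]propanal
Product: 7 tert-butyl{4-[(E)-4-iodobut-3-en-1-yl]-2,6-dimethoxyphenoxy}dimethylsilane
Conditions: CrCl2, CHI3, 1,4-dioxane/THF (6:1), 0 °C to rt, dark
Reagents that add atoms: iodoform (CHI3), IC(I)I
Why: Takai iodoolefination: the geminal dichromium species formed from CHI3 and divalent chromium adds to the aldehyde and eliminates to give the (E)-alkenyl iodide preferentially, which fixes the E geometry of the future C4=C5 bond.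

**Step 5**
Reactants: 8 2-methoxy-4-vinylphenol
Product: 9 tert-butyl(4-ethenyl-2-methoxyphenoxy)dimethylsilane
Conditions: TBSCl, imidazole, DMF, 0 °C to rt
Reagents that add atoms: tert-butyldimethylsilyl chloride (TBSCl), CC(C)(C)[Si](C)(C)Cl
Why: Imidazole-mediated phenol silylation protects the O–H before hydroboration and gives a styrene that is less prone to polymerise than the free vinylphenol.

**Step 6**
Reactants: 9 tert-butyl(4-ethenyl-2-methoxyphenoxy)dimethylsilane; 3 9-borabicyclo[3.3.1]nonane (9-BBN)
Product: 10 9-{2-[4-(tert-butyldimethylsilyloxy)-3-methoxyphenyl]ethyl}-9-borabicyclo[3.3.1]nonane (THF solution under argon)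
Conditions: 9-BBN (0.95 equiv), THF, 0 °C to rt, argon
Reagents that add atoms: 9-borabicyclo[3.3.1]nonane (3), B1C2CCCC1CCC2
Why: Hydroboration of a styrene with 9-BBN is strongly anti-Markovnikov, so a single primary alkylborane (boron on the future C2) should form, and the slight deficit of 9-BBN leaves no B–H to reduce the enone in the next step.

**Step 7**
Reactants: 10 9-{2-[4-(tert-butyldimethylsilyloxy)-3-methoxyphenyl]ethyl}-9-borabicyclo[3.3.1]nonane; 11 carbon monoxide; 7 tert-butyl{4-[(E)-4-iodobut-3-en-1-yl]-2,6-dimethoxyphenoxy}dimethylsilane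
Product: 12 (E)-1-[4-(tert-butyldimethylsilyloxy)-3-methoxyphenyl]-7-[4-(tert-butyldimethylsilyloxy)-3,5-dimethoxyphenyl]hept-4-en-3-one
Conditions: Pd(PPh3)4 (5 mol %), K3PO4, CO (1 atm), benzene/THF, rt, dark
Reagents that add atoms: carbon monoxide (11), [C-]#[O+]
Why: Zerovalent palladium inserts into the C–I bond of 7 with retention of the E geometry, CO inserts into the alkenyl–palladium bond of the divalent palladium intermediate to form the C3–C4 bond, phosphate-assisted transfer of the primary alkyl group from boron follows, and reductive elimination forms the C2–C3 bond and releases the ketone. The closest known reaction type is the carbonylative Suzuki–Miyaura coupling of B-alkyl-9-BBN reagents with 1-iodoalkenes under one atmosphere of CO, which gives α,β-unsaturated ketones. No ring is closed and no stereocentre is created; the only stereo element, the E C4=C5 double bond, arrives ready-made in 7 and none of the elementary steps touches it. The selectivity needed is carbonyl insertion ahead of direct alkyl–alkenyl coupling, and it is secured because transmetalation of an alkylborane at room temperature is slow compared with CO insertion under a CO atmosphere. The silyl ethers keep phenoxides from trapping the acylpalladium intermediate as aryl esters, the primary alkyl group transfers in preference to the secondary bicyclic B–C bonds, and a non-oxidative work-up spares the enone.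

**Step 8**
Reactants: 12 (E)-1-[4-(tert-butyldimethylsilyloxy)-3-methoxyphenyl]-7-[4-(tert-butyldimethylsilyloxy)-3,5-dimethoxyphenyl]hept-4-en-3-one
Product: 13 (E)-1-(4-hydroxy-3-methoxyphenyl)-7-(4-hydroxy-3,5-dimethoxyphenyl)hept-4-en-3-one
Conditions: Bu4NF, AcOH, THF, 0 °C
Reagents that add atoms: none
Why: Fluoride-induced desilylation cleaves both aryl silyl ethers at silicon, and acetic acid protonates each phenoxide as it forms so that the enone should not suffer conjugate addition or double-bond migration.

**Compound list**
1 | 4-allyl-2,6-dimethoxyphenol | C=CCc1cc(OC)c(O)c(OC)c1 | starting material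
2 | (4-allyl-2,6-dimethoxyphenoxy)(tert-butyl)dimethylsilane | C=CCc1cc(OC)c(O[Si](C)(C)C(C)(C)C)c(OC)c1 | intermediate
3 | 9-borabicyclo[3.3.1]nonane (9-BBN) | B1C2CCCC1CCC2 | starting material
4 | 9-{3-[4-(tert-butyldimethylsilyloxy)-3,5-dimethoxyphenyl]propyl}-9-borabicyclo[3.3.1]nonane (not isolated) | COc1cc(CCCB2C3CCCC2CCC3)cc(OC)c1O[Si](C)(C)C(C)(C)C | intermediate
5 | 3-[4-(tert-butyldimethylsilyloxy)-3,5-dimethoxyphenyl]propan-1-ol | COc1cc(CCCO)cc(OC)c1O[Si](C)(C)C(C)(C)C | intermediate
6 | 3-[4-(tert-butyldimethylsilyloxy)-3,5-dimethoxyphenyl]propanal | COc1cc(CCC=O)cc(OC)c1O[Si](C)(C)C(C)(C)C | intermediate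
7 | tert-butyl{4-[(E)-4-iodobut-3-en-1-yl]-2,6-dimethoxyphenoxy}dimethylsilane | I/C=C/CCc1cc(OC)c(O[Si](C)(C)C(C)(C)C)c(OC)c1 | intermediate
8 | 2-methoxy-4-vinylphenol | C=Cc1ccc(O)c(OC)c1 | starting material
9 | tert-butyl(4-ethenyl-2-methoxyphenoxy)dimethylsilane | C=Cc1ccc(O[Si](C)(C)C(C)(C)C)c(OC)c1 | intermediate
10 | 9-{2-[4-(tert-butyldimethylsilyloxy)-3-methoxyphenyl]ethyl}-9-borabicyclo[3.3.1]nonane | COc1cc(CCB2C3CCCC2CCC3)ccc1O[Si](C)(C)C(C)(C)C | intermediate
11 | carbon monoxide | [C-]#[O+] | starting material
12 | (E)-1-[4-(tert-butyldimethylsilyloxy)-3-methoxyphenyl]-7-[4-(tert-butyldimethylsilyloxy)-3,5-dimethoxyphenyl]hept-4-en-3-one | COc1cc(CCC(=O)/C=C/CCc2cc(OC)c(O[Si](C)(C)C(C)(C)C)c(OC)c2)ccc1O[Si](C)(C)C(C)(C)C | intermediate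
13 | (E)-1-(4-hydroxy-3-methoxyphenyl)-7-(4-hydroxy-3,5-dimethoxyphenyl)hept-4-en-3-one | COc1cc(CCC(=O)/C=C/CCc2cc(OC)c(O)c(OC)c2)ccc1O | target

**Step count**
Total: 8 steps. Longest linear sequence: 6 steps (steps 1, 2, 3, 4, 7, 8).

**Steps most likely to fail**

Step 7. Transmetalation of the alkylborane may overtake CO insertion, giving the direct alkyl–alkenyl coupling product, or the catalyst may stall under CO so that little ketone forms. The fallback gives up the carbonylative union and builds the C4=C5 bond by aldol condensation, setting out from aldehyde 6. Purchased zingerone, 4-(4-hydroxy-3-methoxyphenyl)butan-2-one F1, would be silylated (TBSCl, imidazole, DMF) to 4-[4-(tert-butyldimethylsilyloxy)-3-methoxyphenyl]butan-2-one F2. Kinetic deprotonation at the methyl group with LDA in THF at −78 °C would give the lithium enolate F3, which should add to aldehyde 6 to give the racemic β-hydroxy ketone F4. Acid-catalysed dehydration (catalytic p-TsOH, warm toluene) should then give the conjugated E enone and rejoin the route at 12.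

Step 4. E selectivity in the chromium-mediated olefination may be incomplete, so that the Z iodide is carried into the coupling, and some aldehyde may be lost to reduction. The fallback sets out from aldehyde 6 and replaces the olefination by alkyne hydrometalation. One-carbon homologation with lithiated trimethylsilyldiazomethane (Colvin rearrangement, THF, −78 °C to rt) should give the terminal alkyne tert-butyl[4-(but-3-yn-1-yl)-2,6-dimethoxyphenoxy]dimethylsilane F5. Syn hydrozirconation with Cp2Zr(H)Cl in THF would give the (E)-alkenylzirconocene chloride F6, and iodinolysis with I2 with retention should return geometrically pure iodide 7.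

Step 2. The phenolic silyl ether may be partly lost during the basic oxidative work-up, leaving a mixture of protected and free phenol. The fallback sets out from 2 and no longer relies on the silyl ether surviving. After hydroboration to 4 as before, oxidation with NaOH/H2O2 and treatment of the crude with Bu4NF would bring all material to the diol 4-(3-hydroxypropyl)-2,6-dimethoxyphenol F7. Silylation of both hydroxyls (excess TBSCl, imidazole, DMF) would give the bis-silyl ether F8. Selective acidic methanolysis of the primary alkyl silyl ether (catalytic camphorsulfonic acid, MeOH/CH2Cl2, 0 °C), to which the aryl silyl ether is far less sensitive, should return alcohol 5.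

**Further compounds**
F1 | step 7 | 4-(4-hydroxy-3-methoxyphenyl)butan-2-one (zingerone, purchased) | CC(=O)CCc1ccc(O)c(OC)c1
F2 | step 7 | 4-[4-(tert-butyldimethylsilyloxy)-3-methoxyphenyl]butan-2-one | CC(=O)CCc1ccc(O[Si](C)(C)C(C)(C)C)c(OC)c1
F3 | step 7 | lithium 4-[4-(tert-butyldimethylsilyloxy)-3-methoxyphenyl]but-1-en-2-olate (not isolated) | [Li+].C=C([O-])CCc1ccc(O[Si](C)(C)C(C)(C)C)c(OC)c1
F4 | step 7 | racemic 1-[4-(tert-butyldimethylsilyloxy)-3-methoxyphenyl]-7-[4-(tert-butyldimethylsilyloxy)-3,5-dimethoxyphenyl]-5-hydroxyheptan-3-one | COc1cc(CCC(=O)CC(O)CCc2cc(OC)c(O[Si](C)(C)C(C)(C)C)c(OC)c2)ccc1O[Si](C)(C)C(C)(C)C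
F5 | step 4 | tert-butyl[4-(but-3-yn-1-yl)-2,6-dimethoxyphenoxy]dimethylsilane | C#CCCc1cc(OC)c(O[Si](C)(C)C(C)(C)C)c(OC)c1
F6 | step 4 | (E)-alkenylzirconocene chloride from F5 (not isolated; cyclopentadienyl rings drawn σ-bonded) | Cl[Zr](/C=C/CCc1cc(OC)c(O[Si](C)(C)C(C)(C)C)c(OC)c1)(C1C=CC=C1)C1C=CC=C1
F7 | step 2 | 4-(3-hydroxypropyl)-2,6-dimethoxyphenol | COc1cc(CCCO)cc(OC)c1O
F8 | step 2 | tert-butyl{3-[4-(tert-butyldimethylsilyloxy)-3,5-dimethoxyphenyl]propoxy}dimethylsilane | COc1cc(CCCO[Si](C)(C)C(C)(C)C)cc(OC)c1O[Si](C)(C)C(C)(C)C
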